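Ring C of the flavone is cut at three bonds: C4a–C4, C4–C3 and O1–C2. The C4 carbonyl sits between C4a of the phloroglucinol-derived ring A and the C3–C2 unit that carries ring B, and O1 is a ring A phenol oxygen, so an ortho-iodophenol ester, carbon monoxide and a ring B arylacetylene deliver the whole pyranone in one palladium-catalysed carbonylative annulation. The iodide is the threefold-symmetric 2-iodophloroglucinol triacetate; the alkyne already holds the complete erythro (7''R,8''S) side chain, locked as a di-tert-butylsilylene with ring D as its benzyl ether. C-8'' comes from methyl (R)-glycerate by Mitsunobu inversion, C-7'' from a Felkin–Anh aryltitanium addition.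

Key step: step 11

Assumption: locants C-7'', C-8'' and C-9'' follow the target name; partial loss of the 5- or 7-acetate of 21 to the amine in step 11 is taken as harmless because step 12 removes both.

Step 1
Reactants: 1 phloroglucinol (benzene-1,3,5-triol)
Product: 2 2-iodobenzene-1,3,5-triol
Conditions: I2 (1.0 equiv), NaHCO3, THF/H2O, 0 °C
Reagents that add atoms: iodine, II
Why: Electrophilic aromatic iodination; the three ring CH positions of the strongly activated triol are equivalent, and one equivalent of iodine under NaHCO3 buffering at 0 °C should stop at the mono-iodide.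

Step 2
Reactants: 2 2-iodobenzene-1,3,5-triol
Product: 3 2-iodobenzene-1,3,5-triyl triacetate
Conditions: Ac2O, pyridine, CH2Cl2, 0 °C → rt (crude 2 used directly)
Reagents that add atoms: acetic anhydride, CC(=O)OC(C)=O
Why: Pyridine-mediated O-acetylation (nucleophilic acyl substitution) of the crude triol, done at once because the free iodotriol is sensitive to acid and air, should give the stable, threefold-symmetric triacetate.

Step 3
Reactants: 4 methyl (R)-2,2-dimethyl-1,3-dioxolane-4-carboxylate
Product: 5 methyl (R)-2,3-dihydroxypropanoate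
Conditions: p-TsOH·H2O (cat.), MeOH, rt; NaHCO3, evaporate
Reagents that add atoms: none
Why: Acid-catalysed transacetalisation (acetonide methanolysis) frees the 1,2-diol without breaking a bond to C-2, so the (R) centre and the methyl ester stay intact.

Step 4
Reactants: 5 methyl (R)-2,3-dihydroxypropanoate
Product: 6 methyl (R)-3-[(tert-butyldiphenylsilyl)oxy]-2-hydroxypropanoate
Conditions: TBDPSCl (1.05 equiv), imidazole, CH2Cl2, 0 °C
Reagents that add atoms: tert-butyl(chloro)diphenylsilane, CC(C)(C)[Si](Cl)(c1ccccc1)c1ccccc1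
Why: Sterically controlled, imidazole-promoted silylation should take the primary hydroxyl in preference to the hindered and less nucleophilic hydroxyl of the α-hydroxy ester.

Step 5
Reactants: 6 methyl (R)-3-[(tert-butyldiphenylsilyl)oxy]-2-hydroxypropanoate; 7 4-bromo-2,6-dimethoxyphenol
Product: 8 methyl (S)-2-(4-bromo-2,6-dimethoxyphenoxy)-3-[(tert-butyldiphenylsilyl)oxy]propanoate
Conditions: PPh3, DIAD, THF, 0 °C → rt
Reagents that add atoms: none
Why: Mitsunobu reaction; the secondary alcohol is activated as its alkoxyphosphonium ion and displaced by the phenoxide of 7 in an SN2 step with inversion, which is favoured next to the ester carbonyl and turns (R)-C-2 into the (S)-aryl ether that becomes C-8''.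

Step 6
Reactants: 8 methyl (S)-2-(4-bromo-2,6-dimethoxyphenoxy)-3-[(tert-butyldiphenylsilyl)oxy]propanoate
Product: 9 (S)-2-(4-bromo-2,6-dimethoxyphenoxy)-3-[(tert-butyldiphenylsilyl)oxy]propanal
Conditions: iBu2AlH, CH2Cl2, −78 °C; aq. potassium sodium tartrate (KNaC4H4O6)
Reagents that add atoms: none
Why: Partial reduction of the ester with iBu2AlH at −78 °C should stop at the aluminium hemiacetal, which is held by chelation to the α-aryloxy oxygen and releases the aldehyde only on work-up; the crude aldehyde is used at once so that the α-stereocentre is not exposed to base or silica.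

Step 7
Reactants: 9 (S)-2-(4-bromo-2,6-dimethoxyphenoxy)-3-[(tert-butyldiphenylsilyl)oxy]propanal; 10 1-(benzyloxy)-4-bromobenzene
Product: 13 (1R,2S)-1-[4-(benzyloxy)phenyl]-2-(4-bromo-2,6-dimethoxyphenoxy)-3-[(tert-butyldiphenylsilyl)oxy]propan-1-ol, via aryllithium 11 (not isolated), via aryltitanium triisopropoxide 12 (not isolated)
Conditions: 10, n-BuLi, THF, −78 °C; ClTi(OiPr)3, −78 → −40 °C; then 9, −78 → −20 °C; aq. NH4Cl
Reagents that add atoms: none
Why: Bromine–lithium exchange and transmetalation give an aryltitanium triisopropoxide that is chemoselective for the aldehyde (the aryl bromide of 9 is untouched) and too weakly Lewis acidic to chelate, so it should add under Felkin–Anh control, anti to the perpendicular C–OAr bond and past the hydrogen of C-2, which sets C-1 (C-7'') as R, anti (erythro) to (S)-C-8''.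

Step 8
Reactants: 13 (1R,2S)-1-[4-(benzyloxy)phenyl]-2-(4-bromo-2,6-dimethoxyphenoxy)-3-[(tert-butyldiphenylsilyl)oxy]propan-1-ol; 14 ethynyltrimethylsilane
Product: 15 (1R,2S)-1-[4-(benzyloxy)phenyl]-3-[(tert-butyldiphenylsilyl)oxy]-2-{2,6-dimethoxy-4-[(trimethylsilyl)ethynyl]phenoxy}propan-1-ol
Conditions: PdCl2(PPh3)2 (cat.), CuI (cat.), Et3N, DMF, 80 °C, sealed tube
Reagents that add atoms: none
Why: Sonogashira coupling of an aryl bromide whose two ortho positions are free with the silyl-capped alkyne; the free secondary alcohol, the silyl ether and the benzyl ether are inert to the Pd/Cu/amine system.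

Step 9
Reactants: 15 (1R,2S)-1-[4-(benzyloxy)phenyl]-3-[(tert-butyldiphenylsilyl)oxy]-2-{2,6-dimethoxy-4-[(trimethylsilyl)ethynyl]phenoxy}propan-1-ol
Product: 16 (1R,2S)-1-[4-(benzyloxy)phenyl]-2-(4-ethynyl-2,6-dimethoxyphenoxy)propane-1,3-diol
Conditions: TBAF, THF, 0 °C → rt
Reagents that add atoms: none
Why: Fluoride-induced desilylation should cleave the O–Si bond of the silyl ether and the C(sp)–Si bond of the alkynylsilane in one operation, driven by the strength of the Si–F bond, without touching the benzyl ether or either stereocentre.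

Step 10
Reactants: 16 (1R,2S)-1-[4-(benzyloxy)phenyl]-2-(4-ethynyl-2,6-dimethoxyphenoxy)propane-1,3-diol
Product: 17 (4R,5S)-4-[4-(benzyloxy)phenyl]-2,2-di-tert-butyl-5-(4-ethynyl-2,6-dimethoxyphenoxy)-1,3,2-dioxasilinane
Conditions: tBu2Si(OTf)2, 2,6-lutidine, CH2Cl2, 0 °C
Reagents that add atoms: di-tert-butylsilyl bis(trifluoromethanesulfonate), CC(C)(C)[Si](OS(=O)(=O)C(F)(F)F)(OS(=O)(=O)C(F)(F)F)C(C)(C)C
Why: Silylene formation; the bis-triflate bridges the 1,3-diol as a six-membered 1,3,2-dioxasilinane in which the aryl and aryloxy groups can both sit equatorial (trans), as expected for the erythro series, and the terminal alkyne is inert to the silyl triflate under lutidine buffering.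

Step 11
Reactants: 3 2-iodobenzene-1,3,5-triyl triacetate; 17 (4R,5S)-4-[4-(benzyloxy)phenyl]-2,2-di-tert-butyl-5-(4-ethynyl-2,6-dimethoxyphenoxy)-1,3,2-dioxasilinane; 18 carbon monoxide
Product: 21 2-(4-{[(4R,5S)-4-[4-(benzyloxy)phenyl]-2,2-di-tert-butyl-1,3,2-dioxasilinan-5-yl]oxy}-3,5-dimethoxyphenyl)-4-oxo-4H-chromene-5,7-diyl diacetate (5,7-diacetoxyflavone), via triacetoxyphenyl ynone 19 (not isolated), via diethylamino enone phenol 20 (not isolated)
Conditions: CO (1 atm, balloon), PdCl2(PPh3)2 (5 mol %), dppp (5 mol %), thiourea (5 mol %), Et2NH, DBU, DMF, 40 °C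
Reagents that add atoms: none
Why: Oxidative addition of the C–I bond of 3 to zerovalent palladium and CO insertion give an aroyl complex of divalent palladium, which couples with the acetylide of 17 to ynone 19 (C4a–C4 and C4–C3); Et2NH then adds to the ynone and cleaves one ortho acetate, and the phenol of 20 displaces the amine at C2 (O1–C2). The closest known reaction type is the palladium-catalysed carbonylative annulation of ortho-iodophenol acetates with terminal arylacetylenes to flavones, a carbonylative Sonogashira coupling followed by oxa-Michael addition–elimination. Ring C closes in the 6-endo mode, formally 6-endo-dig on the ynone and in practice an addition–elimination at C2 of the β-amino enone. No stereocentre is formed, and C-7'' and C-8'' are ether carbons remote from the reacting sites and inert to the amine bases. The step needs 6-endo closure (flavone) over 5-exo closure (aurone), which the prior conjugate addition of the secondary amine secures by making C2 the site of substitution, and it needs alkyne coupling to outrun amide formation from the aroylpalladium species, which the mild temperature and the dppp/thiourea ligand set should favour. The threefold symmetry of 3 removes any regiochemical question because either ortho acetate gives the same phenol, and the acetates keep the iodoarene electron-poor enough for oxidative addition.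

Step 12
Reactants: 21 2-(4-{[(4R,5S)-4-[4-(benzyloxy)phenyl]-2,2-di-tert-butyl-1,3,2-dioxasilinan-5-yl]oxy}-3,5-dimethoxyphenyl)-4-oxo-4H-chromene-5,7-diyl diacetate
Product: 22 2-(4-{[(4R,5S)-4-[4-(benzyloxy)phenyl]-2,2-di-tert-butyl-1,3,2-dioxasilinan-5-yl]oxy}-3,5-dimethoxyphenyl)-5,7-dihydroxy-4H-chromen-4-one
Conditions: K2CO3, MeOH/THF, 0 °C → rt
Reagents that add atoms: none
Why: Base-catalysed transesterification (methanolysis) of the two aryl acetates, the most electrophilic groups present, should leave the benzyl ether, the chromone and both stereocentres untouched, and any partial opening of the silylene would not matter because step 13 removes it.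

Step 13
Reactants: 22 2-(4-{[(4R,5S)-4-[4-(benzyloxy)phenyl]-2,2-di-tert-butyl-1,3,2-dioxasilinan-5-yl]oxy}-3,5-dimethoxyphenyl)-5,7-dihydroxy-4H-chromen-4-one
Product: 23 2-(4-{[(1R,2S)-1-[4-(benzyloxy)phenyl]-1,3-dihydroxypropan-2-yl]oxy}-3,5-dimethoxyphenyl)-5,7-dihydroxy-4H-chromen-4-one
Conditions: HF·pyridine, pyridine, THF, 0 °C → rt
Reagents that add atoms: none
Why: Fluoride-mediated cleavage of the silylene under pyridine buffering attacks silicon only, so the C-7''–O and C-8''–O bonds and their configurations are preserved.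

Step 14
Reactants: 23 2-(4-{[(1R,2S)-1-[4-(benzyloxy)phenyl]-1,3-dihydroxypropan-2-yl]oxy}-3,5-dimethoxyphenyl)-5,7-dihydroxy-4H-chromen-4-one
Product: 24 (-)-(7''R,8''S)-4'',5,7-trihydroxy-3',5'-dimethoxy-4',8''-oxyflavonolignan-7'',9''-diol
Conditions: H2 (1 atm), Pd/C, THF/MeOH, rt
Reagents that add atoms: none
Why: Catalytic hydrogenolysis of the aryl benzyl ether under neutral conditions at one atmosphere is expected to be much faster than hydrogenolysis of the secondary benzylic alcohol or reduction of the chromone C2=C3 bond, so stopping at full consumption of 23 should deliver the target.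

Compound list

1 | phloroglucinol (benzene-1,3,5-triol) | Oc1cc(O)cc(O)c1 | starting material
2 | 2-iodobenzene-1,3,5-triol | Oc1cc(O)c(I)c(O)c1 | intermediate
3 | 2-iodobenzene-1,3,5-triyl triacetate | CC(=O)Oc1cc(OC(C)=O)c(I)c(OC(C)=O)c1 | intermediate
4 | methyl (R)-2,2-dimethyl-1,3-dioxolane-4-carboxylate | COC(=O)[C@H]1COC(C)(C)O1 | starting material
5 | methyl (R)-2,3-dihydroxypropanoate | COC(=O)[C@H](O)CO | intermediate
6 | methyl (R)-3-[(tert-butyldiphenylsilyl)oxy]-2-hydroxypropanoate | COC(=O)[C@H](O)CO[Si](c1ccccc1)(c1ccccc1)C(C)(C)C | intermediate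
7 | 4-bromo-2,6-dimethoxyphenol | COc1cc(Br)cc(OC)c1O | starting material
8 | methyl (S)-2-(4-bromo-2,6-dimethoxyphenoxy)-3-[(tert-butyldiphenylsilyl)oxy]propanoate | COC(=O)[C@@H](Oc1c(OC)cc(Br)cc1OC)CO[Si](c1ccccc1)(c1ccccc1)C(C)(C)C | intermediate
9 | (S)-2-(4-bromo-2,6-dimethoxyphenoxy)-3-[(tert-butyldiphenylsilyl)oxy]propanal | O=C[C@@H](Oc1c(OC)cc(Br)cc1OC)CO[Si](c1ccccc1)(c1ccccc1)C(C)(C)C | intermediate
10 | 1-(benzyloxy)-4-bromobenzene | Brc1ccc(OCc2ccccc2)cc1 | starting material
11 | [4-(benzyloxy)phenyl]lithium | [Li]c1ccc(OCc2ccccc2)cc1 | intermediate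
12 | [4-(benzyloxy)phenyl]titanium triisopropoxide | CC(C)O[Ti](OC(C)C)(OC(C)C)c1ccc(OCc2ccccc2)cc1 | intermediate
13 | (1R,2S)-1-[4-(benzyloxy)phenyl]-2-(4-bromo-2,6-dimethoxyphenoxy)-3-[(tert-butyldiphenylsilyl)oxy]propan-1-ol | COc1cc(Br)cc(OC)c1O[C@@H](CO[Si](c1ccccc1)(c1ccccc1)C(C)(C)C)[C@H](O)c1ccc(OCc2ccccc2)cc1 | intermediate
14 | ethynyltrimethylsilane | C#C[Si](C)(C)C | starting material
15 | (1R,2S)-1-[4-(benzyloxy)phenyl]-3-[(tert-butyldiphenylsilyl)oxy]-2-{2,6-dimethoxy-4-[(trimethylsilyl)ethynyl]phenoxy}propan-1-ol | COc1cc(C#C[Si](C)(C)C)cc(OC)c1O[C@@H](CO[Si](c1ccccc1)(c1ccccc1)C(C)(C)C)[C@H](O)c1ccc(OCc2ccccc2)cc1 | intermediate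
16 | (1R,2S)-1-[4-(benzyloxy)phenyl]-2-(4-ethynyl-2,6-dimethoxyphenoxy)propane-1,3-diol | COc1cc(C#C)cc(OC)c1O[C@@H](CO)[C@H](O)c1ccc(OCc2ccccc2)cc1 | intermediate
17 | (4R,5S)-4-[4-(benzyloxy)phenyl]-2,2-di-tert-butyl-5-(4-ethynyl-2,6-dimethoxyphenoxy)-1,3,2-dioxasilinane | C#Cc1cc(OC)c(O[C@H]2CO[Si](C(C)(C)C)(C(C)(C)C)O[C@@H]2c2ccc(OCc3ccccc3)cc2)c(OC)c1 | intermediate
18 | carbon monoxide | [C-]#[O+] | starting material
19 | 2-[3-(ring B aryl)prop-2-ynoyl]benzene-1,3,5-triyl triacetate, ring B aryl being the 3,5-dimethoxyphenyl group of 17 with its silylene-protected side chain (ynone) | CC(=O)Oc1cc(OC(C)=O)c(C(=O)C#Cc2cc(OC)c(O[C@H]3CO[Si](C(C)(C)C)(C(C)(C)C)O[C@@H]3c3ccc(OCc4ccccc4)cc3)c(OC)c2)c(OC(C)=O)c1 | intermediate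
20 | 3-(diethylamino)-1-(2-hydroxy-4,6-diacetoxyphenyl)-3-(ring B aryl)prop-2-en-1-one, same ring B aryl, alkene geometry not fixed | CCN(CC)C(=CC(=O)c1c(O)cc(OC(C)=O)cc1OC(C)=O)c1cc(OC)c(O[C@H]2CO[Si](C(C)(C)C)(C(C)(C)C)O[C@@H]2c2ccc(OCc3ccccc3)cc2)c(OC)c1 | intermediate
21 | 2-(4-{[(4R,5S)-4-[4-(benzyloxy)phenyl]-2,2-di-tert-butyl-1,3,2-dioxasilinan-5-yl]oxy}-3,5-dimethoxyphenyl)-4-oxo-4H-chromene-5,7-diyl diacetate | CC(=O)Oc1cc(OC(C)=O)c2c(c1)oc(-c1cc(OC)c(O[C@H]3CO[Si](C(C)(C)C)(C(C)(C)C)O[C@@H]3c3ccc(OCc4ccccc4)cc3)c(OC)c1)cc2=O | intermediate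
22 | 2-(4-{[(4R,5S)-4-[4-(benzyloxy)phenyl]-2,2-di-tert-butyl-1,3,2-dioxasilinan-5-yl]oxy}-3,5-dimethoxyphenyl)-5,7-dihydroxy-4H-chromen-4-one | COc1cc(-c2cc(=O)c3c(O)cc(O)cc3o2)cc(OC)c1O[C@H]1CO[Si](C(C)(C)C)(C(C)(C)C)O[C@@H]1c1ccc(OCc2ccccc2)cc1 | intermediate
23 | 2-(4-{[(1R,2S)-1-[4-(benzyloxy)phenyl]-1,3-dihydroxypropan-2-yl]oxy}-3,5-dimethoxyphenyl)-5,7-dihydroxy-4H-chromen-4-one | COc1cc(-c2cc(=O)c3c(O)cc(O)cc3o2)cc(OC)c1O[C@@H](CO)[C@H](O)c1ccc(OCc2ccccc2)cc1 | intermediate
24 | (-)-(7''R,8''S)-4'',5,7-trihydroxy-3',5'-dimethoxy-4',8''-oxyflavonolignan-7'',9''-diol | COc1cc(-c2cc(=O)c3c(O)cc(O)cc3o2)cc(OC)c1O[C@@H](CO)[C@H](O)c1ccc(O)cc1 | target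

Total step count: 14 (steps 1–2 make the ring A iodide, steps 3–10 the alkyne, step 11 joins them, steps 12–14 unmask the target).
Longest linear sequence: 12 steps (steps 3–14, from 4 to 24).

Steps most likely to fail

First, step 11. The acetates of 3 may be lost to the amine before oxidative addition, leaving an electron-rich iodophenol that reacts slowly. The aroylpalladium intermediate may also be intercepted by diethylamine to give an amide, or closure may go partly 5-exo. The fallback sets out from 17 and comes back to the route at 21, and it supplies the C4 carbonyl from an acid chloride instead of CO. Commercial 2,4,6-trihydroxybenzoic acid would be peracetylated (Ac2O, pyridine, 0 °C) to 2,4,6-triacetoxybenzoic acid F1. Oxalyl chloride with catalytic DMF in CH2Cl2 would convert it into 2,4,6-triacetoxybenzoyl chloride F2. Coupling of F2 with 17 under PdCl2(PPh3)2/CuI/Et3N in THF at room temperature (acyl Sonogashira coupling) should give ynone 19, this time isolated. Treatment of 19 with Et2NH in DMF at 40 °C should then bring about amine addition, ortho-acetate cleavage and 6-endo closure through 20 to 21.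

Second, step 7. Facial selectivity may be eroded by partial chelation of titanium between the carbonyl and ether oxygens, and the aldehyde may epimerise at C-2 before it is consumed. The fallback sets out from 13, taken as the mixture with its C-1 epimer, and comes back at 13 as the single erythro isomer. Dess–Martin periodinane with NaHCO3 in CH2Cl2 would oxidise both epimers to the one ketone (S)-1-[4-(benzyloxy)phenyl]-2-(4-bromo-2,6-dimethoxyphenoxy)-3-[(tert-butyldiphenylsilyl)oxy]propan-1-one F3. Reduction with Zn(BH4)2 in Et2O at −20 °C should pass through the zinc chelate of the carbonyl and aryloxy oxygens, with hydride delivered from the face that carries the C-2 hydrogen (chelation-controlled reduction). In the ketone series this gives the anti alcohol 13.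

Third, step 5. The two ortho methoxy groups of 7 may slow attack on the alkoxyphosphonium ion, so that elimination or acyl-hydrazide formation takes over. The fallback sets out from 6 and comes back at 8. Tf2O and 2,6-lutidine in CH2Cl2 at −78 °C would convert 6 into methyl (R)-3-[(tert-butyldiphenylsilyl)oxy]-2-{[(trifluoromethyl)sulfonyl]oxy}propanoate F4. The potassium phenoxide of 7 (7, K2CO3, MeCN, −20 → 0 °C) would then displace the triflate by an SN2 reaction with inversion to give 8.

Further compounds
F1 | step 11 | 2,4,6-triacetoxybenzoic acid | CC(=O)Oc1cc(OC(C)=O)c(C(=O)O)c(OC(C)=O)c1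
F2 | step 11 | 2,4,6-triacetoxybenzoyl chloride | CC(=O)Oc1cc(OC(C)=O)c(C(Cl)=O)c(OC(C)=O)c1
F3 | step 7 | (S)-1-[4-(benzyloxy)phenyl]-2-(4-bromo-2,6-dimethoxyphenoxy)-3-[(tert-butyldiphenylsilyl)oxy]propan-1-one | COc1cc(Br)cc(OC)c1O[C@@H](CO[Si](c1ccccc1)(c1ccccc1)C(C)(C)C)C(=O)c1ccc(OCc2ccccc2)cc1
F4 | step 5 | methyl (R)-3-[(tert-butyldiphenylsilyl)oxy]-2-{[(trifluoromethyl)sulfonyl]oxy}propanoate | COC(=O)[C@H](OS(=O)(=O)C(F)(F)F)CO[Si](c1ccccc1)(c1ccccc1)C(C)(C)C
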